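Ring positions are numbered on each ring from the carbon that carries the carboxyl carbon (C1). The target is achiral, so no stereocentre has to be set.

## Analysis of the target

The target 15 is a depside. Ring A is a 2,4-dihydroxy-6-propylbenzoyl unit whose carboxyl group is esterified with the C3 oxygen of ring B. Ring B is a benzoic acid with OMe at C2, the ester oxygen at C3, a free OH at C4, H at C5 and a propyl group at C6. There is no stereocentre, so the whole problem is regiochemistry on two benzene rings. The sensitive groups are the aryl ester (hydrolysis or transesterification under base, and acyl shift to the neighbouring C4–OH once that phenol is free), the electron-rich hydroxybenzoic acid (decarboxylation in hot acid) and the free phenols (oxidation). The difficulty has three parts. Ring B is pentasubstituted, with three adjacent oxygens that must end as three different groups. The ester joins a 2,6-disubstituted acid to a phenol flanked on both sides. The propyl group of ring A is meta to both of its oxygens, so electrophilic substitution cannot place it. The strategy rests on one feature: each propyl group is ortho to a carboxyl carbon (ring A C6 beside C1, ring B C6 beside C1–CO2H). In each ring the other ortho position, C2, bears an oxygen substituent, so C6–H is the only ortho C–H of the corresponding benzoic acid, and a carboxylate can direct a metal to it.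

## Retrosynthetic reasoning

**15 to 14.** The two propyl chains are written as allyl groups and the three phenols as benzyl ethers. One catalytic hydrogenation then finishes the synthesis, since it saturates both alkenes and removes all three protecting groups under neutral conditions that leave the aryl ester alone. Benzyl is chosen because it costs no extra step at the end.

**14 to 13 and 4.** The bond between ring B C6 and its allylic CH2 is cut. The free carboxyl group of 13 is the only directing group in the molecule and C6–H is its only ortho C–H, so a carboxylate-directed C–H allylation with allyl acetate 4 can only go to this position. The forward reaction has to metalate C6–H with divalent ruthenium, couple the allyl unit, and leave the aryl ester, the benzyl ethers and the allyl group of ring A untouched. Placing this step last before the hydrogenation means the hardest substituent of ring B is added to a complete skeleton.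

**13 to 12.** The carboxyl group of ring B is taken back to an aldehyde. A carboxylic ester here would have to be cleaved beside the aryl ester, three benzyl ethers and an ortho-allyl aroyl unit. The aldehyde needs no protecting group, is inert in the acylation, and is raised to the acid by a Pinnick oxidation in the same number of steps as a deprotection.

**12 to 5 and 10.** The depside C–O bond is cut between the ring A carbonyl carbon and the ring B C3 oxygen. Acid 5 is activated as its chloride 11 and phenol 10 is acylated. Both partners are hindered, so a forcing acylation is planned. The cut is made here because it divides the molecule into two fragments of similar size, each derived from a cheap hydroxy-aromatic compound.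

**5 to 3 and 4, then 3 to 2 to 1.** The allyl group of ring A is removed by the same C–H disconnection. In 3 the carboxyl group has C2–OBn on one side and C6–H on the other, so again only one position can react. Acid 3 comes from 2,4-dihydroxybenzoic acid 1 by exhaustive benzylation to 2 and saponification. No 5-alkylresorcinol is needed.

**10 to 9 to 8 to 7 to 6.** The three adjacent oxygens of ring B are differentiated on 2,3,4-trihydroxybenzaldehyde 6. O3 and O4 are tied together as a diphenylmethylene ketal in 7, which leaves only the chelated O2–H for methylation to 8. Hydrolysis frees the catechol 9, and the more acidic O4–H, para to the formyl group, is benzylated to give 10 with O3–H free for the ester. Each step uses an intrinsic difference between the hydroxyl groups.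

## Alternatives that were turned down

**Alternative 1:** Ring B is not taken from an aromatic precursor but built around the depside oxygen, cutting ring B at C1–C2 and C5–C6. In the forward direction the bis-silyl diene A4, made from the β-keto ester A3 and already carrying the ring A aroyloxy group on its C2, would add to the alkynoate A2. Loss of the methoxy group on mild acidic work-up would aromatise the adduct to A1.
- For: the polarised diene places the ester oxygen, the C2 and C4 oxygens, the carboxyl carbon and the propyl group in one step. No trioxygenated benzene has to be sorted out. On this point it is stronger than the chosen route, which spends four steps on O2, O3 and O4.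
- Against: A2 is a β-alkyl alkynoate with a single activating group, and A4 is a tetrasubstituted diene whose s-cis form is crowded by the aroyloxy group. The cycloaddition would need heat that a silyl ketene acetal with a neighbouring acyloxy group tolerates poorly.
- Against: A1 has a free C2–OH beside the aryl ester, and its methylation under base invites an aroyl shift from O3 to O2.
- Against: ring A must be supplied with its propyl chain already in place, which this plan does not address.
- Comparison: with diene preparation, methylation, desilylation and debenzylation it is not shorter. The chosen strategy keeps to stable benzenoid intermediates and installs both chains with one reaction type.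

**Alternative 2:** Ring A is cut at C1–C6 together with the depside C–O bond, so a polyketide chain is attached to the ring B phenol and then folded. In the forward direction, heating the dioxinone A6 would release an acylketene. The phenol A7 would trap it to give the aryl triketo ester A8. An amine base and then acid in the same flask would close ring A by aldol condensation of C2 onto the C7 ketone, giving A5.
- For: ring A appears with both hydroxyls free and its propyl group in place, so it needs no protecting groups and no chain installation. Here this alternative is the stronger one.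
- For: the ester is made from a ketene, which avoids the hindered acylation of step 8.
- Against: A8 is an activated aryl ester with an internal enol. Closure through oxygen to a 2-pyrone with expulsion of A7 competes with the C-aldol and would destroy the bond the step is meant to keep. An aryloxide leaves far more readily than the alkoxides for which this folding is dependable.
- Against: A7 is flanked on both sides and is a weaker ketene trap than an alcohol.
- Against: A7 already contains the complete ring B with its propyl group, so the hardest part of the target is only moved into a starting material. A6 costs several steps as well.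
- Comparison: the chosen route solves the ring B chain explicitly and pays for ring A with benzyl ethers that leave in the final hydrogenation at no extra step.

**Alternative 3:** The depside oxygen is removed, tracing the O–C3 bond of ring B to the diaryl ketone A10, in which ring B C3 is bonded directly to the carbonyl carbon. In the forward direction, alkaline peroxide would add to the ketone and ring B, activated by its C4 phenoxide, would migrate from carbon to oxygen (Dakin oxidation) to give A9.
- For: the third oxygen of ring B is created by the rearrangement, so ring B can start from a resorcinol-type precursor and three adjacent oxygens never have to be differentiated. This is a real advantage over the chosen route.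
- Against: A10 is a benzophenone with four ortho substituents, so peroxide addition to its carbonyl is slow.
- Against: the migrating group is not secured. Ring A has alkoxy groups ortho and para to its ipso carbon and should migrate about as readily as ring B, which would give the reversed ester.
- Against: A9 is an aryl ester with a neighbouring phenoxide in alkaline peroxide, conditions that favour perhydrolysis and an O3 to O4 acyl shift. The benzyl ester is exposed to the same conditions.
- Against: both rings must again be prepared with their propyl groups first.
- Comparison: the chosen strategy forms the ester by an ordinary acylation whose direction cannot be reversed, at the price of the protecting-group work on ring B.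

Key step: step 10

## Route

Step 1
Reactants: 1 2,4-dihydroxybenzoic acid
Product: 2 benzyl 2,4-bis(benzyloxy)benzoate
Conditions: BnBr (3.5 equiv), K2CO3 (4 equiv), DMF, 70 °C
Reagents that add atoms: benzyl bromide, BrCc1ccccc1
Why: Exhaustive Williamson alkylation of the carboxylate and both phenoxides; excess reagent and heating should also alkylate the chelated 2-OH.

Step 2
Reactants: 2 benzyl 2,4-bis(benzyloxy)benzoate
Product: 3 2,4-bis(benzyloxy)benzoic acid
Conditions: NaOH (2 M aq.), THF/MeOH, 60 °C; then HCl (aq.) to pH 2
Reagents that add atoms: sodium hydroxide, [Na+].[OH-]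
Why: Saponification of the benzyl ester by acyl–oxygen cleavage; the aryl benzyl ethers are inert to hydroxide.

Step 3
Reactants: 3 2,4-bis(benzyloxy)benzoic acid; 4 allyl acetate
Product: 5 2-allyl-4,6-bis(benzyloxy)benzoic acid
Conditions: 4 (2 equiv), [RuCl2(p-cymene)]2 (3 mol%), K3PO4 (0.5 equiv), MeCN, 50 °C
Reagents that add atoms: none
Why: Carboxylate-directed ortho C–H allylation of a benzoic acid with divalent ruthenium (metalation, alkene insertion, β-acetate elimination). C6–H is the only ortho C–H because C2 bears OBn, so only mono-allylation at one site is possible.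

Step 4
Reactants: 6 2,3,4-trihydroxybenzaldehyde
Product: 7 4-hydroxy-2,2-diphenyl-1,3-benzodioxole-5-carbaldehyde (the O3,O4-diphenylmethylene ketal of 6)
Conditions: Ph2CCl2 (1.2 equiv), Ph2O, 170–175 °C, N2 stream
Reagents that add atoms: dichlorodiphenylmethane, ClC(Cl)(c1ccccc1)c1ccccc1
Why: Ketalisation of a catechol with a geminal dichloride. The O2–H is tied up in a hydrogen bond to the formyl group, so the five-membered ketal should form on the O3/O4 pair.

Step 5
Reactants: 7 4-hydroxy-2,2-diphenyl-1,3-benzodioxole-5-carbaldehyde
Product: 8 4-methoxy-2,2-diphenyl-1,3-benzodioxole-5-carbaldehyde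
Conditions: MeI (1.5 equiv), K2CO3 (2 equiv), DMF, 40 °C
Reagents that add atoms: iodomethane, CI
Why: Williamson O-methylation of the only free phenol; the ketal is stable to base.

Step 6
Reactants: 8 4-methoxy-2,2-diphenyl-1,3-benzodioxole-5-carbaldehyde
Product: 9 3,4-dihydroxy-2-methoxybenzaldehyde
Conditions: AcOH/H2O (4:1), reflux, under N2
Reagents that add atoms: none
Why: Acid hydrolysis of the diaryl ketal through the stabilised diphenylmethyl oxocarbenium ion; the methyl ether and the aldehyde are untouched.

Step 7
Reactants: 9 3,4-dihydroxy-2-methoxybenzaldehyde
Product: 10 4-(benzyloxy)-3-hydroxy-2-methoxybenzaldehyde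
Conditions: BnBr (1.05 equiv), NaHCO3 (1.5 equiv), DMF, 40 °C
Reagents that add atoms: benzyl bromide, BrCc1ccccc1
Why: Regioselective Williamson alkylation. O4–H is para to the formyl group and clearly the more acidic, so the weak base ionises it alone, and O3–H is also shielded by two flanking oxygens.

Step 8
Reactants: 5 2-allyl-4,6-bis(benzyloxy)benzoic acid; 10 4-(benzyloxy)-3-hydroxy-2-methoxybenzaldehyde
Product: 12 6-(benzyloxy)-3-formyl-2-methoxyphenyl 2-allyl-4,6-bis(benzyloxy)benzoate, via 2-allyl-4,6-bis(benzyloxy)benzoyl chloride 11 (not isolated)
Conditions: (COCl)2 (1.3 equiv), DMF (cat.), CH2Cl2, 0 °C to rt, evaporate; then 10, Et3N (3 equiv), DMAP (0.3 equiv), CH2Cl2, 0 °C to reflux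
Reagents that add atoms: oxalyl chloride, O=C(Cl)C(=O)Cl (its chlorine is present in intermediate 11 only)
Why: Acid chloride formation followed by DMAP-catalysed acylation of the phenol, the standard forcing method for aryl esters of 2,6-disubstituted benzoic acids. The aldehyde has no enolisable position and does not interfere.

Step 9
Reactants: 12 6-(benzyloxy)-3-formyl-2-methoxyphenyl 2-allyl-4,6-bis(benzyloxy)benzoate
Product: 13 3-{[2-allyl-4,6-bis(benzyloxy)benzoyl]oxy}-4-(benzyloxy)-2-methoxybenzoic acid
Conditions: NaClO2 (3 equiv), NaH2PO4 (4 equiv), 2-methyl-2-butene (20 equiv), t-BuOH/THF/H2O, 0 °C to rt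
Reagents that add atoms: sodium chlorite, [Na+].[O-]Cl=O
Why: Pinnick oxidation of the aryl aldehyde at about pH 4, where the aryl ester is stable. The large excess of the trisubstituted alkene scavenger takes up the hypochlorous acid before it can reach the allyl group or the alkoxy-substituted rings.

Step 10
Reactants: 13 3-{[2-allyl-4,6-bis(benzyloxy)benzoyl]oxy}-4-(benzyloxy)-2-methoxybenzoic acid; 4 allyl acetate
Product: 14 6-allyl-3-{[2-allyl-4,6-bis(benzyloxy)benzoyl]oxy}-4-(benzyloxy)-2-methoxybenzoic acid
Conditions: 4 (3 equiv), [RuCl2(p-cymene)]2 (5 mol%), K3PO4 (0.5 equiv), MeCN, 50 °C; mildly acidic aqueous work-up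
Reagents that add atoms: none
Why: The closest known reaction type is the carboxylate-directed ruthenium-catalysed ortho C–H allylation of benzoic acids with allyl acetates, applied here to a more elaborate acid. K3PO4 deprotonates 13, the ring B carboxylate replaces chloride on the divalent ruthenium centre, and carboxylate-assisted concerted metalation–deprotonation at C6–H gives a five-membered ruthenacycle. The alkene of 4 coordinates and inserts into the Ru–C6 bond with the aryl group adding to the terminal carbon; β-acetate elimination then releases the allyl arene and a ruthenium acetate that re-enters by ligand exchange, so the metal stays divalent and no oxidant is needed. No ring is closed in the product and no stereocentre is formed. The site selectivity needed is for C6 of ring B, and it is secured because C6–H is the only C–H ortho to the single free carboxyl group (C2 bears OMe), while C5–H is meta and out of reach of the five-membered metallacycle. Ring A cannot compete, as it has no free carboxylate and no C–H ortho to its carbonyl carbon (C2 allyl, C6 OBn), and both positions ortho to the ester oxygen on ring B are substituted. The aryl ester should survive because the sparingly soluble phosphate in MeCN at 50 °C is a poor nucleophile and the ester carbonyl is shielded by two ortho substituents. Any shift of either double bond into conjugation would be harmless, since both chains are saturated in step 11.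

Step 11
Reactants: 14 6-allyl-3-{[2-allyl-4,6-bis(benzyloxy)benzoyl]oxy}-4-(benzyloxy)-2-methoxybenzoic acid
Product: 15 3-[(2,4-dihydroxy-6-propylbenzoyl)oxy]-4-hydroxy-2-methoxy-6-propylbenzoic acid
Conditions: H2 (1 atm), 10% Pd/C, EtOAc, rt
Reagents that add atoms: none
Why: Heterogeneous hydrogenation saturates both terminal alkenes and hydrogenolyses the three aryl benzyl ethers in one operation. The neutral, non-nucleophilic medium should keep the aryl ester in place and avoid acyl shift to the freed C4–OH.

## Compound list

1 | 2,4-dihydroxybenzoic acid | O=C(O)c1ccc(O)cc1O | starting material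
2 | benzyl 2,4-bis(benzyloxy)benzoate | O=C(OCc1ccccc1)c1ccc(OCc2ccccc2)cc1OCc1ccccc1 | intermediate
3 | 2,4-bis(benzyloxy)benzoic acid | O=C(O)c1ccc(OCc2ccccc2)cc1OCc1ccccc1 | intermediate
4 | allyl acetate | C=CCOC(C)=O | starting material
5 | 2-allyl-4,6-bis(benzyloxy)benzoic acid | C=CCc1cc(OCc2ccccc2)cc(OCc2ccccc2)c1C(=O)O | intermediate
6 | 2,3,4-trihydroxybenzaldehyde | O=Cc1ccc(O)c(O)c1O | starting material
7 | 4-hydroxy-2,2-diphenyl-1,3-benzodioxole-5-carbaldehyde | O=Cc1ccc2OC(c3ccccc3)(c3ccccc3)Oc2c1O | intermediate
8 | 4-methoxy-2,2-diphenyl-1,3-benzodioxole-5-carbaldehyde | COc1c(C=O)ccc2OC(c3ccccc3)(c3ccccc3)Oc12 | intermediate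
9 | 3,4-dihydroxy-2-methoxybenzaldehyde | COc1c(C=O)ccc(O)c1O | intermediate
10 | 4-(benzyloxy)-3-hydroxy-2-methoxybenzaldehyde | COc1c(C=O)ccc(OCc2ccccc2)c1O | intermediate
11 | 2-allyl-4,6-bis(benzyloxy)benzoyl chloride | C=CCc1cc(OCc2ccccc2)cc(OCc2ccccc2)c1C(Cl)=O | intermediate (not isolated)
12 | 6-(benzyloxy)-3-formyl-2-methoxyphenyl 2-allyl-4,6-bis(benzyloxy)benzoate | C=CCc1cc(OCc2ccccc2)cc(OCc2ccccc2)c1C(=O)Oc1c(OCc2ccccc2)ccc(C=O)c1OC | intermediate
13 | 3-{[2-allyl-4,6-bis(benzyloxy)benzoyl]oxy}-4-(benzyloxy)-2-methoxybenzoic acid | C=CCc1cc(OCc2ccccc2)cc(OCc2ccccc2)c1C(=O)Oc1c(OCc2ccccc2)ccc(C(=O)O)c1OC | intermediate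
14 | 6-allyl-3-{[2-allyl-4,6-bis(benzyloxy)benzoyl]oxy}-4-(benzyloxy)-2-methoxybenzoic acid | C=CCc1cc(OCc2ccccc2)cc(OCc2ccccc2)c1C(=O)Oc1c(OCc2ccccc2)cc(CC=C)c(C(=O)O)c1OC | intermediate
15 | 3-[(2,4-dihydroxy-6-propylbenzoyl)oxy]-4-hydroxy-2-methoxy-6-propylbenzoic acid | CCCc1cc(O)cc(O)c1C(=O)Oc1c(O)cc(CCC)c(C(=O)O)c1OC | target

## Step count and least certain steps

Total: 11 steps. Longest linear sequence: 8 steps (6 to 15, steps 4 to 11). The ring A branch (steps 1 to 3) joins at step 8.

**Step 10 (key step).** The most likely failure is slow or incomplete metalation of C6–H. The 2-OMe group, buttressed by the 3-aroyloxy group, can twist the carboxylate out of the ring plane, and the free alkene of ring A competes for coordination sites on ruthenium. A secondary risk is loss of the aryl ester on prolonged heating with base. The fallback brings the ring B chain in by cross-coupling before the ester is made. It sets out from 10. Bromination with N-bromosuccinimide in MeCN at 0 °C should go para to the free 3-OH, whose two ortho positions are blocked, giving 4-(benzyloxy)-6-bromo-3-hydroxy-2-methoxybenzaldehyde F1. Stille coupling with allyltributylstannane (Pd(PPh3)4, toluene, 100 °C) should give 6-allyl-4-(benzyloxy)-3-hydroxy-2-methoxybenzaldehyde F2. Acylation with 11 under the conditions of step 8 should give 4-allyl-6-(benzyloxy)-3-formyl-2-methoxyphenyl 2-allyl-4,6-bis(benzyloxy)benzoate F3, and Pinnick oxidation as in step 9 comes back to the route at 14.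

**Step 8.** The most likely failure is slow acyl transfer between a 2,6-disubstituted aroyl chloride and a phenol flanked on both sides, which gives the chloride time to be lost by hydrolysis or by attack on its own allyl double bond. The fallback changes both the order of events and the acylation mechanism. It sets out from 5. Hydrogenation of the alkene alone (H2, RhCl(PPh3)3, benzene/EtOH, which does not cleave benzyl ethers) should give 2,4-bis(benzyloxy)-6-propylbenzoic acid F4. Condensation with 10 using trifluoroacetic anhydride in toluene at rt goes through an acylium-type pathway, which the ortho and para alkoxy groups favour and which is less sensitive to crowding. It should give 6-(benzyloxy)-3-formyl-2-methoxyphenyl 2,4-bis(benzyloxy)-6-propylbenzoate F5. Pinnick oxidation should give 4-(benzyloxy)-3-{[2,4-bis(benzyloxy)-6-propylbenzoyl]oxy}-2-methoxybenzoic acid F6. The ruthenium-catalysed allylation of ring B with 4 should give 6-allyl-4-(benzyloxy)-3-{[2,4-bis(benzyloxy)-6-propylbenzoyl]oxy}-2-methoxybenzoic acid F7, and hydrogenation over Pd/C comes back at 15.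

**Step 4.** The most likely failure is ketalisation on the wrong diol pair (O2/O3) or decomposition of the aldehyde at the high temperature. The fallback uses the low reactivity of the chelated O2–H instead of a bridge. It sets out from 6. BnBr (2 equiv) with K2CO3 in acetone should give 3,4-bis(benzyloxy)-2-hydroxybenzaldehyde F8. MeI with K2CO3 in DMF should give 3,4-bis(benzyloxy)-2-methoxybenzaldehyde F9. Hydrogenolysis (H2, Pd/C, EtOAc, stopped after uptake of two equivalents so that the aldehyde is not reduced) comes back at 9.

**Step 7.** The most likely failure is incomplete discrimination between O4 and O3, leading to alkylation at O3 or at both oxygens. The fallback fixes the O4 benzyl ether first and masks O3 temporarily. It sets out from 6. BnBr (1 equiv) with NaHCO3 in DMF should alkylate the most acidic O4–H to give 4-(benzyloxy)-2,3-dihydroxybenzaldehyde F10. Formation of the dianion (NaH, 2.2 equiv, DMSO/THF) and addition of chloromethyl methyl ether (1 equiv) should alkylate the non-chelated O3 to give 4-(benzyloxy)-2-hydroxy-3-(methoxymethoxy)benzaldehyde F11. MeI with K2CO3 should give 4-(benzyloxy)-2-methoxy-3-(methoxymethoxy)benzaldehyde F12, and HCl in MeOH removes the acetal and comes back at 10.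

## Further compounds

F1 | step 10 | 4-(benzyloxy)-6-bromo-3-hydroxy-2-methoxybenzaldehyde | COc1c(C=O)c(Br)cc(OCc2ccccc2)c1O
F2 | step 10 | 6-allyl-4-(benzyloxy)-3-hydroxy-2-methoxybenzaldehyde | COc1c(C=O)c(CC=C)cc(OCc2ccccc2)c1O
F3 | step 10 | 4-allyl-6-(benzyloxy)-3-formyl-2-methoxyphenyl 2-allyl-4,6-bis(benzyloxy)benzoate | C=CCc1cc(OCc2ccccc2)cc(OCc2ccccc2)c1C(=O)Oc1c(OCc2ccccc2)cc(CC=C)c(C=O)c1OC
F4 | step 8 | 2,4-bis(benzyloxy)-6-propylbenzoic acid | CCCc1cc(OCc2ccccc2)cc(OCc2ccccc2)c1C(=O)O
F5 | step 8 | 6-(benzyloxy)-3-formyl-2-methoxyphenyl 2,4-bis(benzyloxy)-6-propylbenzoate | CCCc1cc(OCc2ccccc2)cc(OCc2ccccc2)c1C(=O)Oc1c(OCc2ccccc2)ccc(C=O)c1OC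
F6 | step 8 | 4-(benzyloxy)-3-{[2,4-bis(benzyloxy)-6-propylbenzoyl]oxy}-2-methoxybenzoic acid | CCCc1cc(OCc2ccccc2)cc(OCc2ccccc2)c1C(=O)Oc1c(OCc2ccccc2)ccc(C(=O)O)c1OC
F7 | step 8 | 6-allyl-4-(benzyloxy)-3-{[2,4-bis(benzyloxy)-6-propylbenzoyl]oxy}-2-methoxybenzoic acid | CCCc1cc(OCc2ccccc2)cc(OCc2ccccc2)c1C(=O)Oc1c(OCc2ccccc2)cc(CC=C)c(C(=O)O)c1OC
F8 | step 4 | 3,4-bis(benzyloxy)-2-hydroxybenzaldehyde | O=Cc1ccc(OCc2ccccc2)c(OCc2ccccc2)c1O
F9 | step 4 | 3,4-bis(benzyloxy)-2-methoxybenzaldehyde | COc1c(C=O)ccc(OCc2ccccc2)c1OCc1ccccc1
F10 | step 7 | 4-(benzyloxy)-2,3-dihydroxybenzaldehyde | O=Cc1ccc(OCc2ccccc2)c(O)c1O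
F11 | step 7 | 4-(benzyloxy)-2-hydroxy-3-(methoxymethoxy)benzaldehyde | COCOc1c(OCc2ccccc2)ccc(C=O)c1O
F12 | step 7 | 4-(benzyloxy)-2-methoxy-3-(methoxymethoxy)benzaldehyde | COCOc1c(OCc2ccccc2)ccc(C=O)c1OC
A1 | alternative 1 | benzyl 3-{[2,4-bis(benzyloxy)-6-propylbenzoyl]oxy}-4-(tert-butyldimethylsilyloxy)-2-hydroxy-6-propylbenzoate | CCCc1cc(O[Si](C)(C)C(C)(C)C)c(OC(=O)c2c(CCC)cc(OCc3ccccc3)cc2OCc2ccccc2)c(O)c1C(=O)OCc1ccccc1
A2 | alternative 1 | benzyl hex-2-ynoate | CCCC#CC(=O)OCc1ccccc1
A3 | alternative 1 | methyl 2-{[2,4-bis(benzyloxy)-6-propylbenzoyl]oxy}-3-oxobutanoate | CCCc1cc(OCc2ccccc2)cc(OCc2ccccc2)c1C(=O)OC(C(C)=O)C(=O)OC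
A4 | alternative 1 | 3-(tert-butyldimethylsilyloxy)-1-methoxy-1-(trimethylsilyloxy)buta-1,3-dien-2-yl 2,4-bis(benzyloxy)-6-propylbenzoate | CCCc1cc(OCc2ccccc2)cc(OCc2ccccc2)c1C(=O)OC(=C(OC)O[Si](C)(C)C)C(=C)O[Si](C)(C)C(C)(C)C
A5 | alternative 2 | benzyl 4-(benzyloxy)-3-[(2,4-dihydroxy-6-propylbenzoyl)oxy]-2-methoxy-6-propylbenzoate | CCCc1cc(O)cc(O)c1C(=O)Oc1c(OCc2ccccc2)cc(CCC)c(C(=O)OCc2ccccc2)c1OC
A6 | alternative 2 | 6-(2,4-dioxoheptyl)-2,2-dimethyl-4H-1,3-dioxin-4-one | CCCC(=O)CC(=O)CC1=CC(=O)OC(C)(C)O1
A7 | alternative 2 | benzyl 4-(benzyloxy)-3-hydroxy-2-methoxy-6-propylbenzoate | CCCc1cc(OCc2ccccc2)c(O)c(OC)c1C(=O)OCc1ccccc1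
A8 | alternative 2 | benzyl 4-(benzyloxy)-2-methoxy-6-propyl-3-[(3,5,7-trioxodecanoyl)oxy]benzoate | CCCC(=O)CC(=O)CC(=O)CC(=O)Oc1c(OCc2ccccc2)cc(CCC)c(C(=O)OCc2ccccc2)c1OC
A9 | alternative 3 | benzyl 3-{[2,4-bis(benzyloxy)-6-propylbenzoyl]oxy}-4-hydroxy-2-methoxy-6-propylbenzoate | CCCc1cc(OCc2ccccc2)cc(OCc2ccccc2)c1C(=O)Oc1c(O)cc(CCC)c(C(=O)OCc2ccccc2)c1OC
A10 | alternative 3 | benzyl 3-[2,4-bis(benzyloxy)-6-propylbenzoyl]-4-hydroxy-2-methoxy-6-propylbenzoate | CCCc1cc(OCc2ccccc2)cc(OCc2ccccc2)c1C(=O)c1c(O)cc(CCC)c(C(=O)OCc2ccccc2)c1OC
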